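Time came first: the 30 min of these runs is shorter than 83.3 min, the reciprocal of the forward constant, so I expected flasks caught on their way up.

all flasks: time 30 min

| charge | substrate |
|---|---|
| blue | 0.0050 M |
| red | 0.015 M |
| violet | 0.040 M |
| grey | 0.12 M |

    substrate ⇌ target + by-product (K1 = 0.019 M, k1 = 0.012 min⁻¹)
    target + by-product → side product (k2 = 0.76 L mol⁻¹ min⁻¹)

- "hardly changes" means that all values lie within two and a half points (for a concentration: within two and a half percent of the largest)
- run time (blue): 30 min

1. amount of target at the end, in percent of the substrate charged for blue, red, violet, grey, in this order
2. the shape of the row from first to last (falls all the way / falls, then rises / hardly changes / rises all the way / rises, then falls)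

For a thin charge I took the target as the plain first-order turnover of substrate, 30.2% of the charge, whatever the charge. But target and by-product are born in pairs, so their concentrations stay equal, and two losses, the back step and the second step, run on the square of c(target) with the summed constant 1.39 L mol⁻¹ min⁻¹. That gave the other end: a plateau, the quasi-steady state, where forward formation equals this loss. For grey the plateau was 26.8% of the charge. But had grey reached it in the time given?

To join the ends I used the crossover charge, the charge at which target made at the initial rate over the whole run just equals the plateau: 0.0665 M. Blue's charge is less than this and grey's is more, so I put blue on the thin-charge side and grey on the plateau side. With substrate held fixed, c(target) climbs as a tanh, and the end percentage is the forward constant times the time, multiplied by tanh(u)/u, where u is the root of charge over crossover charge. For grey u is 1.34, the factor is 0.650, and the result is 23.4%. Yet substrate does fall, so the straight 36.0% overstates the start. I replaced it with the 30.2% above, a patch rather than a solution. My row became 29.5%, 28.1%, 25.3% and 19.6%, falling from blue to grey.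

The forecast gave 29.5%, 28.3%, 25.7% and 20%, shape falls all the way, on the ground that “the second-order loss grows with concentration”. From red on, its values stood slightly above mine.

The simulation gave 29.6%, 28.4%, 25.8% and 20.4%, shape falls all the way, so the forecast held.

Grey was charged at 1.80 crossover charges, past the join. The short time allowed is part of why grey still held 20.4% of target: after 300 min it stood at 11.1%. The back reaction of target + by-product to substrate is part of grey's shortfall: the run without it gained 3.1 percentage points. I carried the crossover charge to that second flask, grey with the back step struck out, where the summed constant shrinks to 0.76 L mol⁻¹ min⁻¹ and the crossover charge moves to 0.122 M. There u is 0.992, which gives 23.1%, and that run stood at 23.5%.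

The numbers are those of an exercise; the flask was simulated.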